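**Strategy.** Everything rests on opening ring C of the upper (catechol-bearing) flavan unit at the aryl ether bond O1–C8a. The key step, a palladium-catalysed intramolecular O-arylation, closes this pyran in one operation: the C2 hydroxyl of an acyclic all-syn 1-(2-bromo-3,4-dibenzyloxyphenyl)-3-arylpropane-1,3-diol 2-benzyl ether attacks C8a. No bond to C2 is broken, so the syn C2/C3 pair from a glycolate aldol becomes the 2,3-cis ring that O1–C2 closures do not deliver. The step exploits the 7,8-dioxygenated ring A, whose C8a is ortho to both the C4a–C4 bond and O8. The lower unit is made alike, and a biomimetic C4–C6 cation coupling joins the two.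

Key step: step 10

Remark: flavan numbering (O1, C2, C3, C4, C4a, C5 to C8, C8a) is used for both halves. The "upper unit" carries the 3,4-dihydroxyphenyl ring and the "lower unit" the 4-hydroxyphenyl ring. Acyclic precursors are numbered along the propane chain, with C1 next to the bromoaryl ring.

Remark: the boron enolate 7 and the aryl Grignard reagent 11 are each generated once, as cold solutions. Each batch is divided between the two branches, which are run side by side.

## Route

Step 1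
Reactants: 1 3-bromocatechol
Product: 2 1,2-bis(benzyloxy)-3-bromobenzene
Conditions: BnBr (2.3 equiv), K2CO3, DMF, 60 °C
Reagents that add atoms: benzyl bromide, BrCc1ccccc1
Why: Williamson ether synthesis, in which both phenoxides of the catechol are alkylated by the reactive benzylic bromide.

Step 2
Reactants: 2 1,2-bis(benzyloxy)-3-bromobenzene
Product: 3 1,2-bis(benzyloxy)-3-bromo-4-iodobenzene
Conditions: NIS (1.05 equiv), TFA (10 mol %), MeCN, 0 °C → rt
Reagents that add atoms: N-iodosuccinimide, O=C1CCC(=O)N1I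
Why: Electrophilic aromatic iodination should occur para to the C1 benzyloxy group, the only alkoxy group able to lie in the ring plane (the C2 benzyloxy group is twisted by its two ortho neighbours), which places iodine next to bromine.

Step 3
Reactants: 4 (S)-4-benzyl-1,3-oxazolidin-2-one; 5 (benzyloxy)acetyl chloride
Product: 6 (S)-4-benzyl-3-[(benzyloxy)acetyl]-1,3-oxazolidin-2-one
Conditions: n-BuLi, THF, −78 °C; then 5, −78 → 0 °C
Reagents that add atoms: none
Why: N-acylation of the lithiated oxazolidinone by the acid chloride gives the glycolate imide needed for an Evans aldol reaction.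

Step 4
Reactants: 6 (S)-4-benzyl-3-[(benzyloxy)acetyl]-1,3-oxazolidin-2-one
Product: 7 (S)-4-benzyl-3-[(Z)-2-(benzyloxy)-1-[(dibutylboranyl)oxy]ethenyl]-1,3-oxazolidin-2-one, the (Z)-dibutylboron enolate of 6, kept as a CH2Cl2 solution
Conditions: Bu2BOTf (1.1 equiv), Et3N (1.3 equiv), CH2Cl2, −78 → 0 °C, then −78 °C; solution divided by cannula into two portions for steps 5 and 11
Reagents that add atoms: dibutylboron triflate, CCCCB(CCCC)OS(=O)(=O)C(F)(F)F
Why: Soft enolisation of the N-acyl oxazolidinone, in which boron coordination acidifies the α-hydrogen and the amine removes it from the conformer that avoids allylic strain, should give the (Z)-enolate only; the enolate is stable in solution at −78 °C, so one batch serves both aldol reactions.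

Step 5
Reactants: 7 (Z)-dibutylboron enolate of 6; 8 3,4-bis(benzyloxy)benzaldehyde
Product: 9 (S)-4-benzyl-3-[(2S,3R)-2-(benzyloxy)-3-[3,4-bis(benzyloxy)phenyl]-3-hydroxypropanoyl]-1,3-oxazolidin-2-one
Conditions: first portion of the solution of 7, CH2Cl2, −78 °C; 8, −78 → 0 °C; pH 7 buffer, MeOH, H2O2
Reagents that add atoms: none
Why: Evans syn-aldol reaction, in which the (Z)-boron enolate reacts through a chair Zimmerman–Traxler transition state on the face opposite the auxiliary benzyl group, setting chain C2 (S) and C3 (R) as the syn pair that becomes flavan C3 and C2.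

Step 6
Reactants: 9 (S)-4-benzyl-3-[(2S,3R)-2-(benzyloxy)-3-[3,4-bis(benzyloxy)phenyl]-3-hydroxypropanoyl]-1,3-oxazolidin-2-one
Product: 10 (2S,3R)-2-(benzyloxy)-3-[3,4-bis(benzyloxy)phenyl]-3-hydroxy-N-methoxy-N-methylpropanamide
Conditions: MeNHOMe·HCl, AlMe3, CH2Cl2, −10 °C → rt
Reagents that add atoms: N,O-dimethylhydroxylamine hydrochloride, CNOC.Cl
Why: Weinreb amide formation by aluminium amide transamidation, which is assisted by the free β-hydroxyl and removes the auxiliary without touching the two stereocentres.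

Step 7
Reactants: 3 1,2-bis(benzyloxy)-3-bromo-4-iodobenzene
Product: 11 [3,4-bis(benzyloxy)-2-bromophenyl]magnesium chloride, kept as a THF solution of its LiCl complex
Conditions: i-PrMgCl·LiCl (1.05 equiv), THF, −40 °C, 1 h; solution held at −40 °C and divided into two portions for steps 8 and 13
Reagents that add atoms: isopropylmagnesium chloride (as its LiCl complex), CC(C)[Mg]Cl
Why: Iodine–magnesium exchange with the turbo-Grignard reagent is far faster at C–I than at C–Br, and the ortho-bromoaryl Grignard reagent should not collapse to an aryne at −40 °C.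

Step 8
Reactants: 10 (2S,3R)-2-(benzyloxy)-3-[3,4-bis(benzyloxy)phenyl]-3-hydroxy-N-methoxy-N-methylpropanamide; 11 [3,4-bis(benzyloxy)-2-bromophenyl]magnesium chloride
Product: 12 (2S,3R)-2-(benzyloxy)-1-[3,4-bis(benzyloxy)-2-bromophenyl]-3-[3,4-bis(benzyloxy)phenyl]-3-hydroxypropan-1-one
Conditions: 10, i-PrMgCl (1.0 equiv), THF, −40 °C; then first portion of the solution of 11 (1.5 equiv), −40 → 0 °C; aq NH4Cl
Reagents that add atoms: none
Why: Addition of an aryl Grignard reagent to a Weinreb amide, in which the hydroxyl is first masked as its magnesium alkoxide and the chelated tetrahedral intermediate survives until work-up, so that only one aryl group adds and the aryl ketone results.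

Step 9
Reactants: 12 (2S,3R)-2-(benzyloxy)-1-[3,4-bis(benzyloxy)-2-bromophenyl]-3-[3,4-bis(benzyloxy)phenyl]-3-hydroxypropan-1-one
Product: 13 (1S,2S,3R)-2-(benzyloxy)-1-[3,4-bis(benzyloxy)-2-bromophenyl]-3-[3,4-bis(benzyloxy)phenyl]propane-1,3-diol (all-syn)
Conditions: Et2BOMe, THF/MeOH (4:1), −78 °C; NaBH4, −78 °C; pH 7 buffer, H2O2
Reagents that add atoms: none
Why: Narasaka–Prasad reduction, in which the diethylboron chelate of the β-hydroxy ketone takes external hydride axially to give the 1,3-syn diol and so sets C1 (S), a centre that only carries the leaving group and is erased in step 16.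

Step 10
Reactants: 13 (1S,2S,3R)-2-(benzyloxy)-1-[3,4-bis(benzyloxy)-2-bromophenyl]-3-[3,4-bis(benzyloxy)phenyl]propane-1,3-diol
Product: 14 (2R,3R,4S)-3,7,8-tris(benzyloxy)-2-[3,4-bis(benzyloxy)phenyl]chroman-4-ol (2,3-cis-3,4-trans)
Conditions: Pd(OAc)2 (5 mol %), 2-(di-tert-butylphosphino)-1,1'-binaphthyl (6 mol %), Cs2CO3 (2.5 equiv), toluene, 70 °C
Reagents that add atoms: none
Why: Zerovalent palladium (formed from Pd(OAc)2 and the bulky phosphine) inserts into the C8a–Br bond, the caesium alkoxide of the C2 hydroxyl replaces bromide on palladium, and C–O reductive elimination forms O1–C8a. The closest known reaction type is the Buchwald–Hartwig intramolecular etherification of 3-(2-bromoaryl)propan-1-ols to chromans, which is established for secondary alcohols and proceeds without loss of configuration at the carbinol carbon. Ring C is closed as a six-membered ring by reductive elimination from a seven-membered aryl–palladium alkoxide chelate, and no other ring is formed. No stereocentre is created: C2, C3 and C4 keep their configuration because no bond to them is broken, so the syn C2/C3 pair of 13 becomes the 2,3-cis pair and the syn C3/C4 pair the 3,4-trans pair of 14. The step needs chemoselectivity among the oxygen nucleophiles, which the substrate secures because O3 is benzylated and the C4 hydroxyl could only close a four-membered ring, and it needs reductive elimination to outrun β-hydride elimination of the benzylic alkoxide, for which the di-tert-butylphosphine ligand is chosen.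

Step 11
Reactants: 7 (Z)-dibutylboron enolate of 6; 15 4-(benzyloxy)benzaldehyde
Product: 16 (S)-4-benzyl-3-[(2S,3R)-2-(benzyloxy)-3-[4-(benzyloxy)phenyl]-3-hydroxypropanoyl]-1,3-oxazolidin-2-one
Conditions: second portion of the solution of 7, CH2Cl2, −78 °C; 15, −78 → 0 °C; pH 7 buffer, MeOH, H2O2
Reagents that add atoms: none
Why: Evans syn-aldol reaction with the same enolate and the same facial control as in step 5, setting the syn pair that becomes C3 and C2 of the lower unit.

Step 12
Reactants: 16 (S)-4-benzyl-3-[(2S,3R)-2-(benzyloxy)-3-[4-(benzyloxy)phenyl]-3-hydroxypropanoyl]-1,3-oxazolidin-2-one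
Product: 17 (2S,3R)-2-(benzyloxy)-3-[4-(benzyloxy)phenyl]-3-hydroxy-N-methoxy-N-methylpropanamide
Conditions: MeNHOMe·HCl, AlMe3, CH2Cl2, −10 °C → rt
Reagents that add atoms: N,O-dimethylhydroxylamine hydrochloride, CNOC.Cl
Why: Weinreb amide formation by aluminium amide transamidation, as in step 6.

Step 13
Reactants: 17 (2S,3R)-2-(benzyloxy)-3-[4-(benzyloxy)phenyl]-3-hydroxy-N-methoxy-N-methylpropanamide; 11 [3,4-bis(benzyloxy)-2-bromophenyl]magnesium chloride
Product: 18 (2S,3R)-2-(benzyloxy)-1-[3,4-bis(benzyloxy)-2-bromophenyl]-3-[4-(benzyloxy)phenyl]-3-hydroxypropan-1-one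
Conditions: 17, i-PrMgCl (1.0 equiv), THF, −40 °C; then second portion of the solution of 11 (1.5 equiv), −40 → 0 °C; aq NH4Cl
Reagents that add atoms: none
Why: Addition of the aryl Grignard reagent to the Weinreb amide through a stable chelated tetrahedral intermediate, as in step 8.

Step 14
Reactants: 18 (2S,3R)-2-(benzyloxy)-1-[3,4-bis(benzyloxy)-2-bromophenyl]-3-[4-(benzyloxy)phenyl]-3-hydroxypropan-1-one
Product: 19 (1R,2S,3R)-2-(benzyloxy)-1-[3,4-bis(benzyloxy)-2-bromophenyl]-3-[4-(benzyloxy)phenyl]propane-1,3-diol (2,3-syn-1,2-anti)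
Conditions: Me4NBH(OAc)3 (5 equiv), MeCN/AcOH (1:1), −30 °C
Reagents that add atoms: none
Why: Evans–Saksena reduction, in which the triacetoxyborohydride is bound by the C3 hydroxyl and delivers hydride intramolecularly through a chair transition state to give the 1,3-anti diol, setting C1 (R), the future C4 of the lower unit.

Step 15
Reactants: 19 (1R,2S,3R)-2-(benzyloxy)-1-[3,4-bis(benzyloxy)-2-bromophenyl]-3-[4-(benzyloxy)phenyl]propane-1,3-diol
Product: 20 (2R,3R,4R)-3,7,8-tris(benzyloxy)-2-[4-(benzyloxy)phenyl]chroman-4-ol (all-cis)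
Conditions: Pd(OAc)2 (5 mol %), 2-(di-tert-butylphosphino)-1,1'-binaphthyl (6 mol %), Cs2CO3 (2.5 equiv), toluene, 70 °C
Reagents that add atoms: none
Why: The same Buchwald–Hartwig intramolecular etherification as in step 10 closes the lower pyran with retention at all three carbinol carbons, so the syn C2/C3 and anti C3/C4 pairs of 19 become the all-cis ring of 20.

Step 16
Reactants: 14 (2R,3R,4S)-3,7,8-tris(benzyloxy)-2-[3,4-bis(benzyloxy)phenyl]chroman-4-ol; 20 (2R,3R,4R)-3,7,8-tris(benzyloxy)-2-[4-(benzyloxy)phenyl]chroman-4-ol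
Product: 21 (2R,3R,4R)-3,7,8-tris(benzyloxy)-2-[4-(benzyloxy)phenyl]-6-{(2R,3R,4R)-3,7,8-tris(benzyloxy)-2-[3,4-bis(benzyloxy)phenyl]chroman-4-yl}chroman-4-ol (nona-O-benzyl ether of the target; the upper C4 has the spatial arrangement of the target and its descriptor differs only through the priorities of the benzyl ethers)
Conditions: 20 (3 equiv), BF3·OEt2 (1.5 equiv), CH2Cl2, −78 → −30 °C, slow addition of 14; aq NaHCO3
Reagents that add atoms: none
Why: Biomimetic Friedel–Crafts coupling of a flavan-4-yl cation, in which BF3 ionises the quasi-axial 4-hydroxyl of 14 (the quasi-equatorial 4-hydroxyl of 20 is stereoelectronically slow to leave) and C6 of 20 (para to O1, ortho to the C7 ether) attacks C4 on the face anti to the axial 3-benzyloxy group, setting the 3,4-trans centre C4 of the upper unit.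

Step 17
Reactants: 21 nona-O-benzyl ether of the target
Product: 22 (2R,3R,4R)-6-[(2R,3R,4S)-2-(3,4-dihydroxyphenyl)-3,7,8-trihydroxychroman-4-yl]-2-(4-hydroxyphenyl)chromane-3,4,7,8-tetraol (target)
Conditions: H2 (1 atm), Pd(OH)2/C, THF/MeOH (1:1), rt; filtration under argon, Sephadex LH-20
Reagents that add atoms: none
Why: Catalytic hydrogenolysis should cleave all nine benzyl ethers under neutral conditions, where the secondary benzylic hydroxyl at C4 of the lower unit and the diarylmethine C4 of the upper unit are expected to survive.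

## Compound list

1 | 3-bromocatechol | Oc1cccc(Br)c1O | starting material
2 | 1,2-bis(benzyloxy)-3-bromobenzene | Brc1cccc(OCc2ccccc2)c1OCc1ccccc1 | intermediate
3 | 1,2-bis(benzyloxy)-3-bromo-4-iodobenzene | Ic1ccc(OCc2ccccc2)c(OCc2ccccc2)c1Br | intermediate
4 | (S)-4-benzyl-1,3-oxazolidin-2-one | O=C1N[C@@H](Cc2ccccc2)CO1 | starting material
5 | (benzyloxy)acetyl chloride | O=C(Cl)COCc1ccccc1 | starting material
6 | (S)-4-benzyl-3-[(benzyloxy)acetyl]-1,3-oxazolidin-2-one | O=C(COCc1ccccc1)N1[C@@H](Cc2ccccc2)COC1=O | intermediate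
7 | (S)-4-benzyl-3-[(Z)-2-(benzyloxy)-1-[(dibutylboranyl)oxy]ethenyl]-1,3-oxazolidin-2-one ((Z)-dibutylboron enolate of 6) | CCCCB(CCCC)O/C(=C\OCc1ccccc1)N1[C@@H](Cc2ccccc2)COC1=O | intermediate
8 | 3,4-bis(benzyloxy)benzaldehyde | O=Cc1ccc(OCc2ccccc2)c(OCc2ccccc2)c1 | starting material
9 | (S)-4-benzyl-3-[(2S,3R)-2-(benzyloxy)-3-[3,4-bis(benzyloxy)phenyl]-3-hydroxypropanoyl]-1,3-oxazolidin-2-one | O=C([C@@H](OCc1ccccc1)[C@H](O)c1ccc(OCc2ccccc2)c(OCc2ccccc2)c1)N1[C@@H](Cc2ccccc2)COC1=O | intermediate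
10 | (2S,3R)-2-(benzyloxy)-3-[3,4-bis(benzyloxy)phenyl]-3-hydroxy-N-methoxy-N-methylpropanamide | CON(C)C(=O)[C@@H](OCc1ccccc1)[C@H](O)c1ccc(OCc2ccccc2)c(OCc2ccccc2)c1 | intermediate
11 | [3,4-bis(benzyloxy)-2-bromophenyl]magnesium chloride | Cl[Mg]c1ccc(OCc2ccccc2)c(OCc2ccccc2)c1Br | intermediate
12 | (2S,3R)-2-(benzyloxy)-1-[3,4-bis(benzyloxy)-2-bromophenyl]-3-[3,4-bis(benzyloxy)phenyl]-3-hydroxypropan-1-one | O=C(c1ccc(OCc2ccccc2)c(OCc2ccccc2)c1Br)[C@@H](OCc1ccccc1)[C@H](O)c1ccc(OCc2ccccc2)c(OCc2ccccc2)c1 | intermediate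
13 | (1S,2S,3R)-2-(benzyloxy)-1-[3,4-bis(benzyloxy)-2-bromophenyl]-3-[3,4-bis(benzyloxy)phenyl]propane-1,3-diol | O[C@@H](c1ccc(OCc2ccccc2)c(OCc2ccccc2)c1Br)[C@@H](OCc1ccccc1)[C@H](O)c1ccc(OCc2ccccc2)c(OCc2ccccc2)c1 | intermediate
14 | (2R,3R,4S)-3,7,8-tris(benzyloxy)-2-[3,4-bis(benzyloxy)phenyl]chroman-4-ol | O[C@H]1c2ccc(OCc3ccccc3)c(OCc3ccccc3)c2O[C@H](c2ccc(OCc3ccccc3)c(OCc3ccccc3)c2)[C@@H]1OCc1ccccc1 | intermediate
15 | 4-(benzyloxy)benzaldehyde | O=Cc1ccc(OCc2ccccc2)cc1 | starting material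
16 | (S)-4-benzyl-3-[(2S,3R)-2-(benzyloxy)-3-[4-(benzyloxy)phenyl]-3-hydroxypropanoyl]-1,3-oxazolidin-2-one | O=C([C@@H](OCc1ccccc1)[C@H](O)c1ccc(OCc2ccccc2)cc1)N1[C@@H](Cc2ccccc2)COC1=O | intermediate
17 | (2S,3R)-2-(benzyloxy)-3-[4-(benzyloxy)phenyl]-3-hydroxy-N-methoxy-N-methylpropanamide | CON(C)C(=O)[C@@H](OCc1ccccc1)[C@H](O)c1ccc(OCc2ccccc2)cc1 | intermediate
18 | (2S,3R)-2-(benzyloxy)-1-[3,4-bis(benzyloxy)-2-bromophenyl]-3-[4-(benzyloxy)phenyl]-3-hydroxypropan-1-one | O=C(c1ccc(OCc2ccccc2)c(OCc2ccccc2)c1Br)[C@@H](OCc1ccccc1)[C@H](O)c1ccc(OCc2ccccc2)cc1 | intermediate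
19 | (1R,2S,3R)-2-(benzyloxy)-1-[3,4-bis(benzyloxy)-2-bromophenyl]-3-[4-(benzyloxy)phenyl]propane-1,3-diol | O[C@H](c1ccc(OCc2ccccc2)c(OCc2ccccc2)c1Br)[C@@H](OCc1ccccc1)[C@H](O)c1ccc(OCc2ccccc2)cc1 | intermediate
20 | (2R,3R,4R)-3,7,8-tris(benzyloxy)-2-[4-(benzyloxy)phenyl]chroman-4-ol | O[C@@H]1c2ccc(OCc3ccccc3)c(OCc3ccccc3)c2O[C@H](c2ccc(OCc3ccccc3)cc2)[C@@H]1OCc1ccccc1 | intermediate
21 | (2R,3R,4R)-3,7,8-tris(benzyloxy)-2-[4-(benzyloxy)phenyl]-6-{(2R,3R,4R)-3,7,8-tris(benzyloxy)-2-[3,4-bis(benzyloxy)phenyl]chroman-4-yl}chroman-4-ol | O(Cc6ccccc6)c1ccc([C@H]2Oc3c(cc([C@H]4c5ccc(OCc6ccccc6)c(OCc6ccccc6)c5O[C@H](c5ccc(OCc6ccccc6)c(OCc6ccccc6)c5)[C@@H]4OCc4ccccc4)c(OCc6ccccc6)c3OCc3ccccc3)[C@@H](O)[C@H]2OCc2ccccc2)cc1 | intermediate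
22 | (2R,3R,4R)-6-[(2R,3R,4S)-2-(3,4-dihydroxyphenyl)-3,7,8-trihydroxychroman-4-yl]-2-(4-hydroxyphenyl)chromane-3,4,7,8-tetraol | Oc1ccc([C@H]2Oc3c(cc([C@H]4c5ccc(O)c(O)c5O[C@H](c5ccc(O)c(O)c5)[C@@H]4O)c(O)c3O)[C@@H](O)[C@H]2O)cc1 | target

## Step count and risks

Total step count: 17. Longest linear sequence: 9 steps (steps 3, 4, 5, 6, 8, 9, 10, 16, 17).

Steps most likely to fail:

1. Step 16. What may go wrong: loss of chemoselectivity between two benzylic alcohols under one Lewis acid (ionisation of the 4-hydroxyl of the nucleophile), self-condensation of the electrophile through its own C6, competing attack through C5 of the nucleophile, and elimination of the cation to a flav-3-ene. The fallback sets out from 14 and comes back to the route at 21. The 4-hydroxyl of 14 would be exchanged for sulfur (BnSH, ZnI2, CH2Cl2, −20 °C) to give the 3,4-trans thioether (2R,3S,4S)-4-(benzylsulfanyl)-3,7,8-tris(benzyloxy)-2-[3,4-bis(benzyloxy)phenyl]chromane F1. Its C–S bond alone would then be activated by the thiophilic salt AgBF4 (THF, 0 °C) in the presence of 20, whose hydroxyl is not ionised by silver, and the same anti attack at C4 should give 21.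

2. Step 10. What may go wrong: β-hydride elimination from the palladium alkoxide (oxidation of a benzylic alcohol with hydrodebromination) and slow oxidative addition into the hindered, electron-rich C–Br bond. The fallback sets out from 10 and comes back to the route at 14; it forms the same O1–C8a bond by nucleophilic aromatic substitution on a fluoroarene, with no transition metal. 3-Fluorocatechol would be benzylated (BnBr, K2CO3, DMF) to 1,2-bis(benzyloxy)-3-fluorobenzene F2 and brominated (NBS, MeCN) para to the in-plane benzyloxy group to 1,2-bis(benzyloxy)-4-bromo-3-fluorobenzene F3. Bromine–lithium exchange (n-BuLi, THF, −78 °C) would give [3,4-bis(benzyloxy)-2-fluorophenyl]lithium F4, which would add to 10 (hydroxyl first deprotonated with i-PrMgCl) to give (2S,3R)-2-(benzyloxy)-1-[3,4-bis(benzyloxy)-2-fluorophenyl]-3-[3,4-bis(benzyloxy)phenyl]-3-hydroxypropan-1-one F5. Narasaka–Prasad reduction as in step 9 would give (1S,2S,3R)-2-(benzyloxy)-1-[3,4-bis(benzyloxy)-2-fluorophenyl]-3-[3,4-bis(benzyloxy)phenyl]propane-1,3-diol F6. KN(SiMe3)2 (2.2 equiv) and 18-crown-6 in THF/DMF (0 → 60 °C) would then close the ring by intramolecular displacement of fluoride by the C3 alkoxide to give 14.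

3. Step 17. What may go wrong: hydrogenolysis of the benzylic C4–O bond of the lower unit once the para phenol is unveiled, or ionisation of that alcohol on the catalyst surface. The fallback sets out from 21 and comes back to the route at 22. Dess–Martin periodinane (CH2Cl2, NaHCO3) would oxidise the only free hydroxyl to give (2R,3S)-3,7,8-tris(benzyloxy)-2-[4-(benzyloxy)phenyl]-6-{(2R,3R,4R)-3,7,8-tris(benzyloxy)-2-[3,4-bis(benzyloxy)phenyl]chroman-4-yl}chroman-4-one F7. Hydrogenolysis (H2, Pd(OH)2/C, THF/MeOH) would then meet no benzylic alcohol and give (2R,3S)-6-[(2R,3R,4S)-2-(3,4-dihydroxyphenyl)-3,7,8-trihydroxychroman-4-yl]-3,7,8-trihydroxy-2-(4-hydroxyphenyl)chroman-4-one F8. NaBH4 (EtOH, 0 °C) would reduce the ketone by hydride attack anti to the axial 3-hydroxyl, restoring the 3,4-cis 4-ol of 22.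

Further compounds
F1 | step 16 | (2R,3S,4S)-4-(benzylsulfanyl)-3,7,8-tris(benzyloxy)-2-[3,4-bis(benzyloxy)phenyl]chromane | c1ccccc1CS[C@H]1c2ccc(OCc3ccccc3)c(OCc3ccccc3)c2O[C@H](c2ccc(OCc3ccccc3)c(OCc3ccccc3)c2)[C@@H]1OCc1ccccc1
F2 | step 10 | 1,2-bis(benzyloxy)-3-fluorobenzene | Fc1cccc(OCc2ccccc2)c1OCc1ccccc1
F3 | step 10 | 1,2-bis(benzyloxy)-4-bromo-3-fluorobenzene | Brc1ccc(OCc2ccccc2)c(OCc2ccccc2)c1F
F4 | step 10 | [3,4-bis(benzyloxy)-2-fluorophenyl]lithium | [Li]c1ccc(OCc2ccccc2)c(OCc2ccccc2)c1F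
F5 | step 10 | (2S,3R)-2-(benzyloxy)-1-[3,4-bis(benzyloxy)-2-fluorophenyl]-3-[3,4-bis(benzyloxy)phenyl]-3-hydroxypropan-1-one | O=C(c1ccc(OCc2ccccc2)c(OCc2ccccc2)c1F)[C@@H](OCc1ccccc1)[C@H](O)c1ccc(OCc2ccccc2)c(OCc2ccccc2)c1
F6 | step 10 | (1S,2S,3R)-2-(benzyloxy)-1-[3,4-bis(benzyloxy)-2-fluorophenyl]-3-[3,4-bis(benzyloxy)phenyl]propane-1,3-diol | O[C@@H](c1ccc(OCc2ccccc2)c(OCc2ccccc2)c1F)[C@@H](OCc1ccccc1)[C@H](O)c1ccc(OCc2ccccc2)c(OCc2ccccc2)c1
F7 | step 17 | (2R,3S)-3,7,8-tris(benzyloxy)-2-[4-(benzyloxy)phenyl]-6-{(2R,3R,4R)-3,7,8-tris(benzyloxy)-2-[3,4-bis(benzyloxy)phenyl]chroman-4-yl}chroman-4-one | O(Cc6ccccc6)c1ccc([C@H]2Oc3c(cc([C@H]4c5ccc(OCc6ccccc6)c(OCc6ccccc6)c5O[C@H](c5ccc(OCc6ccccc6)c(OCc6ccccc6)c5)[C@@H]4OCc4ccccc4)c(OCc6ccccc6)c3OCc3ccccc3)C(=O)[C@H]2OCc2ccccc2)cc1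
F8 | step 17 | (2R,3S)-6-[(2R,3R,4S)-2-(3,4-dihydroxyphenyl)-3,7,8-trihydroxychroman-4-yl]-3,7,8-trihydroxy-2-(4-hydroxyphenyl)chroman-4-one | Oc1ccc([C@H]2Oc3c(cc([C@H]4c5ccc(O)c(O)c5O[C@H](c5ccc(O)c(O)c5)[C@@H]4O)c(O)c3O)C(=O)[C@H]2O)cc1
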